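In the elm run, substrate plus self-condensation product, both counted in substrate units, comes to 37.9% at 80.0 min. In the cedar run, charged at 0.25 M rather than 0.38 M, the same sum is 38.6% at 80.0 min. In the elm run it already stood at 38.9% at 30.0 min, so in that run the sum barely moves while substrate turns into product. The mean over the last two readings of both runs is 38.3%; call it P, the pool, the share of the charge that escaped the reagent. The ash run, with 1.7 equiv of reagent and a charge of 0.50 M, ends lower, at 20.5%. The flask has the equivalents of cedar and elm, and this reckoning gives it the same P, although its charge of 0.50 M lies above both of theirs.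

| flask | substrate | reagent | remark | time |
|---|---|---|---|---|
| cedar | 0.25 M | 1.1 equiv | run made earlier |  |
| elm | 0.38 M | 1.1 equiv | run made earlier |  |
| ash | 0.50 M | 1.7 equiv | run made earlier |  |
| flask | 0.50 M | 1.10 equiv |  | 80 min |

| run | time / min | substrate / % | self-condensation product / % | tetra adduct / % |
|---|---|---|---|---|
| cedar | 15.0 | 30.8 | 6.3 | 2.8 |
| cedar | 30.0 | 26.6 | 14.5 | 0 |
| cedar | 50.0 | 22.7 | 16.7 | 1.7 |
| cedar | 60.0 | 21.2 | 18.8 | 2.7 |
| cedar | 80.0 | 16.2 | 22.4 | 2.1 |
| cedar | 90.0 | 16.5 | 22.1 | 2.3 |
| elm | 6.00 | 32.4 | 7.1 | 4.2 |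
| elm | 20.0 | 25.9 | 12.8 | 0.7 |
| elm | 30.0 | 22.4 | 16.5 | 2.9 |
| elm | 50.0 | 18.4 | 20.9 | 3.5 |
| elm | 80.0 | 14.3 | 23.6 | 2.3 |
| elm | 90.0 | 12.8 | 25.5 | 1.8 |
| ash | 8.00 | 20.2 | 4.8 | 7.0 |
| ash | 15.0 | 17.5 | 6.3 | 8.3 |
| ash | 25.0 | 16.4 | 8.9 | 6.4 |
| ash | 50.0 | 10.3 | 13.0 | 6.7 |
| ash | 90.0 | 7.5 | 13.0 | 7.6 |

(standard deviation of a reading: 1 percentage point)

- concentration of substrate at 80 min, in M
- concentration of self-condensation product at 80 min, in M
- concentration of tetra adduct at 80 min, in M

- a species is counted by the substrate in it: one self-condensation product counts as two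

In cedar and elm substrate falls fast and then creeps, which this reckoning reads as a fast stage with the limiting reagent, followed by self-condensation of the pool. For a second-order loss, the reciprocal of the substrate concentration climbs in a straight line. Between 20.0 min and 90.0 min the elm readings give a slope κ of 0.149 L mol⁻¹ min⁻¹. Treating the reagent stage as instantaneous, this reckoning starts the flask's tail at P times 0.50 M and puts its substrate at 0.0585 M at 80 min. Each self-condensation product takes two substrate, so the substrate lost in that tail gives an estimated 0.0666 M of product. The late tetra adduct readings of cedar and elm average 2.12%, which this reckoning carries over to the flask as 0.0106 M.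

The forecast, “Extrapolating to 0.50 M” from the two lower charges, gives 0.0625 M, 0.064 M and 0.0115 M, with more substrate and less product than this reckoning.

    substrate + reagent → mono adduct (k = 0.0371 L mol⁻¹ s⁻¹)
    reagent + mono adduct → bis adduct (k = 0.0615 L mol⁻¹ s⁻¹)
    reagent + bis adduct → tris adduct (k = 0.0490 L mol⁻¹ s⁻¹)
    reagent + tris adduct → tetra adduct (k = 0.0217 L mol⁻¹ s⁻¹)
    2 substrate → self-condensation product (k = 0.00121 L mol⁻¹ s⁻¹)

The flask gives 0.0586 M substrate, 0.0694 M self-condensation product and 0.0100 M tetra adduct. Its substrate and product together make 39.5% of the charge, against a pool P of 38.3%. The same recipe read at 20 min is the second test: P and κ give 0.122 M substrate, and that flask holds 0.120 M.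

(The readings are simulated from invented constants.)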